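**Plan**
Retrosynthetic cuts, in order: the O4–aroyl ester bond; the C8–CH3 bond and the C7=C8 unsaturation; the C4–isopropyl bond (back to a C4 ketone, then a C4 carbinol); the C6–O and C5–H bonds (back to a C5=C6 alkene); last, in one operation, the ring bonds C7–C8 and C1–C10.
Enabling feature: the seven-membered ring (C1, C5, C6, C7, C8, C9, C10) consists of the ketone triad C8–C9(=O)–C10 and the four-carbon run C7–C6–C5–C1. C5 and C1 are also members of the five-membered ring (C1–C5). The ring therefore maps onto a 2-oxyallyl cation plus a 1-vinylcyclopentene whose far diene terminus is the methyl-bearing carbon C1.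
Forward order: the five-membered ring is bought as 3-methylcyclopentenone and made into the vinylcyclopentene. The seven-membered ring then closes in a single (4+3) step. O6/H5, the isopropyl group, the aroate and the C7=C8(CH3) enone follow in that order.
Stereochemistry: a CBS reduction sets C4–O (S, β). This silyloxy group steers the cycloaddition (C1, methyl β) and then the hydroboration (H5 and O6 α). After its oxidation to the ketone, the angular methyl group steers isopropyl addition to the α face, which rebuilds C4 with O β.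

Key step: step 6

Numbering remark: carotane locants are used in all bicyclic names (not von Baeyer locants). C1 is the quaternary ring-fusion carbon, C2 and C3 are the cyclopentane CH2 groups, C4 is the isopropyl carbinol carbon and C5 is the ring-fusion CH. C6 is the carbinol, C7=C8 the alkene, C9 the ketone and C10 a CH2. β is the face of the C1 methyl group. TBS = tert-butyldimethylsilyl, TBDPS = tert-butyldiphenylsilyl.
Assumption on the chemistry: the SMILES places the 4-hydroxybenzoate on the tertiary oxygen at C4 and leaves the C6 hydroxyl free; the route is built for exactly this regioisomer.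

**Step 1**
Reactants: 1 3-methylcyclopent-2-en-1-one
Product: 3 2-bromo-3-methylcyclopent-2-en-1-one, via dibromoketone 2 (not isolated)
Conditions: Br2 (1.05 equiv), CH2Cl2, 0 °C; then Et3N (1.5 equiv), 0 °C to rt
Reagents that add atoms: bromine, BrBr
Why: Bromination–dehydrobromination: bromine adds across the enone C=C and triethylamine removes the acidic α-hydrogen with loss of the tertiary β-bromide (E1cB), a standard route to α-bromoenones that leaves no stereocentre.

**Step 2**
Reactants: 3 2-bromo-3-methylcyclopent-2-en-1-one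
Product: 4 (S)-2-bromo-3-methylcyclopent-2-en-1-ol
Conditions: (R)-Me-CBS oxazaborolidine [(R)-1-methyl-3,3-diphenyltetrahydro-1H,3H-pyrrolo[1,2-c][1,3,2]oxazaborole] (15 mol %), BH3·SMe2, THF, 0 °C; MeOH quench
Reagents that add atoms: none
Why: Corey–Bakshi–Shibata reduction: the bromoalkenyl arm of the ketone acts as the large group and the ring CH2 as the small one, so borane bound to the (R)-oxazaborolidine should deliver hydride to the face that gives the (S)-carbinol, the future C4 centre with its oxygen β.

**Step 3**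
Reactants: 4 (S)-2-bromo-3-methylcyclopent-2-en-1-ol
Product: 5 (S)-[(2-bromo-3-methylcyclopent-2-en-1-yl)oxy](tert-butyl)dimethylsilane
Conditions: t-BuMe2SiCl, imidazole, DMF, rt
Reagents that add atoms: tert-butyldimethylsilyl chloride, CC(C)(C)[Si](C)(C)Cl
Why: Imidazole-promoted O-silylation of a secondary allylic alcohol leaves the stereocentre unchanged; the TBS group is large enough to screen the β face in steps 6 and 8 and is later more labile than TBDPS.

**Step 4**
Reactants: 5 (S)-[(2-bromo-3-methylcyclopent-2-en-1-yl)oxy](tert-butyl)dimethylsilane; 6 potassium vinyltrifluoroborate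
Product: 7 (S)-tert-butyldimethyl[(3-methyl-2-vinylcyclopent-2-en-1-yl)oxy]silane
Conditions: PdCl2(dppf) (5 mol %), Cs2CO3 (3 equiv), THF–H2O 9:1, 75 °C
Reagents that add atoms: none
Why: Suzuki–Miyaura coupling: zerovalent palladium inserts into the alkenyl carbon–bromine bond, the vinyl group is transferred from the slowly hydrolysed trifluoroborate and reductive elimination gives the 1,3-diene, while aqueous carbonate leaves silyl ether and carbinol centre untouched.

**Step 5**
Reactants: 8 2-methoxypropene
Product: 9 2-methoxyallyl bromide (3-bromo-2-methoxyprop-1-ene)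
Conditions: N-bromosuccinimide, pentane, 0 °C to rt, dark; filter, distil from K2CO3
Reagents that add atoms: N-bromosuccinimide, O=C1CCC(=O)N1Br
Why: Electrophilic bromination of an enol ether with allylic transposition: bromine transfer to the CH2 terminus gives an oxocarbenium ion that loses a proton from its methyl group to the succinimide anion, which restores the enol ether next to the new CH2Br group.

**Step 6**
Reactants: 7 (S)-tert-butyldimethyl[(3-methyl-2-vinylcyclopent-2-en-1-yl)oxy]silane; 9 2-methoxyallyl bromide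
Product: 12 (1R,4S)-4-(tert-butyldimethylsilyloxy)-1-methylbicyclo[5.3.0]dec-5-en-9-one, via 2-methoxyallyl cation 10 (not isolated), via methyl enol ether 11 (not isolated)
Conditions: 9 (3 equiv, slow addition), AgO2CCF3 (3 equiv), Na2CO3 (excess), pentane–CH2Cl2, −30 to 0 °C, dark; filter; then 0.1 M HCl, THF, 0 °C
Reagents that add atoms: water, O; silver trifluoroacetate, [Ag+].[O-]C(=O)C(F)(F)F (counter-ion of 10 only)
Why: Silver-assisted ionisation of 9 gives the 2-methoxyallyl cation 10, a three-carbon two-π-electron partner, which adds to the cisoid rotamer of diene 7 in a (4+3) cycloaddition; the closest known reaction type is the cycloaddition of this cation and of related oxyallyl cations to open-chain and cyclic 1,3-dienes. Bond formation should be strongly asynchronous: the unsubstituted terminus C7 bonds first (C7–C8), the charge passes into the C6–C5–C1 allyl cation with most of its weight on tertiary C1, and the enol ether carbon C10 then closes the seven-membered ring at C1 (a 7-endo-trig capture of the allyl cation, overall a suprafacial [4π+2π] closure), so the congested quaternary bond is made within one molecule. Proton loss to Na2CO3 gives enol ether 11, and brief dilute acid hydrolyses it to the C9 ketone without harming the TBS ether. C1 is the only new stereocentre and is controlled by the C4 silyloxy group: the three-carbon chain must swing past C5 to reach C1 and should do so on the α face, anti to the β-OTBS group, which leaves the C1 methyl group β (1R). No regiochemical issue arises because 10 is symmetric; the selectivity needed is closure at C1 in preference to collapse at C6 (five-membered ring) or proton loss, and it is supported by the higher cation character of tertiary C1 and by the C4 substituent, which crowds the transoid rotamer (C7 against C4) from which the seven-membered ring cannot form.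

**Step 7**
Reactants: 12 (1R,4S)-4-(tert-butyldimethylsilyloxy)-1-methylbicyclo[5.3.0]dec-5-en-9-one
Product: 13 (1R,4S)-4-(tert-butyldimethylsilyloxy)-9,9-(ethylenedioxy)-1-methylbicyclo[5.3.0]dec-5-ene
Conditions: Me3SiOCH2CH2OSiMe3, Me3SiOTf (5 mol %), CH2Cl2, −78 to −40 °C; pyridine quench
Reagents that add atoms: 1,2-bis(trimethylsilyloxy)ethane, C[Si](C)(C)OCCO[Si](C)(C)C
Why: Aprotic acetalisation with the bis-silylated diol under Me3SiOTf catalysis (Noyori acetalisation) is driven by formation of the Si–O–Si bond and runs at low temperature, so the allylic TBS ether and the position of the C5=C6 alkene should be preserved.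

**Step 8**
Reactants: 13 (1R,4S)-4-(tert-butyldimethylsilyloxy)-9,9-(ethylenedioxy)-1-methylbicyclo[5.3.0]dec-5-ene
Product: 15 (1R,4S,5S,6S)-4β-(tert-butyldimethylsilyloxy)-9,9-(ethylenedioxy)-1β-methyl-5αH-bicyclo[5.3.0]decan-6α-ol, via alkylborane 14 (not isolated)
Conditions: BH3·THF, THF, 0 °C to rt; then NaOH, 30% H2O2, 0 °C to rt
Reagents that add atoms: hydrogen peroxide, OO; borane–tetrahydrofuran, B.C1CCOC1 (boron of 14 only)
Why: Brown hydroboration–oxidation: boron goes to the less substituted C6 and hydrogen to C5 in a syn addition on the α face, because the β face carries both the pseudoaxial C1 methyl group and the C4 silyloxy group, and the C–B bond is oxidised with retention, which sets H5 and O6 both α and makes the ring fusion trans.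

**Step 9**
Reactants: 15 4β-(tert-butyldimethylsilyloxy)-9,9-(ethylenedioxy)-1β-methyl-5αH-bicyclo[5.3.0]decan-6α-ol
Product: 16 4β-(tert-butyldimethylsilyloxy)-6α-(tert-butyldiphenylsilyloxy)-9,9-(ethylenedioxy)-1β-methyl-5αH-bicyclo[5.3.0]decane
Conditions: t-BuPh2SiCl, imidazole, 4-(dimethylamino)pyridine (cat.), DMF, 40 °C
Reagents that add atoms: tert-butyldiphenylsilyl chloride, CC(C)(C)[Si](Cl)(c1ccccc1)c1ccccc1
Why: Imidazole-promoted O-silylation of the equatorial secondary alcohol; TBDPS is chosen because it resists acidic fluoride far better than TBS and migrates reluctantly.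

**Step 10**
Reactants: 16 4β-(tert-butyldimethylsilyloxy)-6α-(tert-butyldiphenylsilyloxy)-9,9-(ethylenedioxy)-1β-methyl-5αH-bicyclo[5.3.0]decane
Product: 17 6α-(tert-butyldiphenylsilyloxy)-9,9-(ethylenedioxy)-1β-methyl-5αH-bicyclo[5.3.0]decan-4β-ol
Conditions: HF·pyridine, pyridine, THF, 0 °C to rt
Reagents that add atoms: none
Why: Chemoselective fluoride-mediated desilylation: under pyridine-buffered HF the dimethyl-tert-butylsilyl ether is cleaved much faster than the diphenyl analogue, and the buffered medium should leave the dioxolane intact.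

**Step 11**
Reactants: 17 6α-(tert-butyldiphenylsilyloxy)-9,9-(ethylenedioxy)-1β-methyl-5αH-bicyclo[5.3.0]decan-4β-ol
Product: 18 6α-(tert-butyldiphenylsilyloxy)-9,9-(ethylenedioxy)-1β-methyl-5αH-bicyclo[5.3.0]decan-4-one
Conditions: (n-Pr4N)RuO4 (5 mol %), N-methylmorpholine N-oxide, 4 Å molecular sieves, CH2Cl2, rt
Reagents that add atoms: none
Why: Ley–Griffith oxidation: the (n-Pr4N)RuO4/N-oxide system is neutral and anhydrous, so the hindered pseudoaxial alcohol should be oxidised without epimerisation at C5 or β-elimination of the C6 silyloxy group.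

**Step 12**
Reactants: 18 6α-(tert-butyldiphenylsilyloxy)-9,9-(ethylenedioxy)-1β-methyl-5αH-bicyclo[5.3.0]decan-4-one
Product: 19 6α-(tert-butyldiphenylsilyloxy)-9,9-(ethylenedioxy)-4α-isopropyl-1β-methyl-5αH-bicyclo[5.3.0]decan-4β-ol
Conditions: CeCl3 (anhydrous), i-PrMgCl, THF, −78 °C, 1 h; then 18, −78 to −30 °C; aq NH4Cl
Reagents that add atoms: isopropylmagnesium chloride, CC(C)[Mg]Cl
Why: Organocerium 1,2-addition: weakly basic, oxophilic i-PrCeCl2 suppresses enolisation, β-elimination and β-hydride reduction, and in the trans-fused ketone the angular C1 methyl group lies syn-axial to the β trajectory, so isopropyl should enter from the α face and leave the new hydroxyl β.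

**Step 13**
Reactants: 20 4-hydroxybenzoic acid
Product: 21 tert-butyldimethylsilyl 4-(tert-butyldimethylsilyloxy)benzoate
Conditions: t-BuMe2SiCl (2.4 equiv), imidazole, DMF, rt
Reagents that add atoms: tert-butyldimethylsilyl chloride, CC(C)(C)[Si](C)(C)Cl
Why: Exhaustive imidazole-promoted silylation converts phenol and carboxylic acid into silyl ether and silyl ester in one operation.

**Step 14**
Reactants: 21 tert-butyldimethylsilyl 4-(tert-butyldimethylsilyloxy)benzoate
Product: 22 4-(tert-butyldimethylsilyloxy)benzoyl chloride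
Conditions: (COCl)2, N,N-dimethylformamide (cat.), CH2Cl2, 0 °C to rt
Reagents that add atoms: oxalyl chloride, ClC(=O)C(=O)Cl
Why: Conversion of a silyl ester into the acid chloride by the Vilsmeier-type chloroiminium species from oxalyl chloride and DMF: the silyl group leaves as its chloride and no HCl is formed, so the aryl silyl ether survives.

**Step 15**
Reactants: 19 6α-(tert-butyldiphenylsilyloxy)-9,9-(ethylenedioxy)-4α-isopropyl-1β-methyl-5αH-bicyclo[5.3.0]decan-4β-ol; 22 4-(tert-butyldimethylsilyloxy)benzoyl chloride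
Product: 24 6α-(tert-butyldiphenylsilyloxy)-9,9-(ethylenedioxy)-4α-isopropyl-1β-methyl-5αH-bicyclo[5.3.0]decan-4β-yl 4-(tert-butyldimethylsilyloxy)benzoate, via lithium alkoxide 23 (not isolated)
Conditions: LiN(SiMe3)2, THF, −40 °C; then 22, −40 °C to rt
Reagents that add atoms: lithium hexamethyldisilazide, [Li+].C[Si](C)(C)[N-][Si](C)(C)C (lithium of 23 only)
Why: Acylation of a preformed tertiary lithium alkoxide with an acid chloride is the established answer for tertiary alcohols that resist amine-catalysed esterification; C4 keeps its configuration because only the O–H bond reacts, and pseudoaxial O4 and equatorial O6 are poorly aligned for a six-membered silyl transfer.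

**Step 16**
Reactants: 24 6α-(tert-butyldiphenylsilyloxy)-9,9-(ethylenedioxy)-4α-isopropyl-1β-methyl-5αH-bicyclo[5.3.0]decan-4β-yl 4-(tert-butyldimethylsilyloxy)benzoate
Product: 25 6α-(tert-butyldiphenylsilyloxy)-4α-isopropyl-1β-methyl-9-oxo-5αH-bicyclo[5.3.0]decan-4β-yl 4-(tert-butyldimethylsilyloxy)benzoate
Conditions: pyridinium p-toluenesulfonate (cat.), acetone–H2O 10:1, 55 °C
Reagents that add atoms: water, O
Why: Acid-catalysed acetal hydrolysis with pyridinium p-toluenesulfonate is mild enough for the tertiary ester, the aryl TBS ether and the TBDPS ether.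

**Step 17**
Reactants: 25 6α-(tert-butyldiphenylsilyloxy)-4α-isopropyl-1β-methyl-9-oxo-5αH-bicyclo[5.3.0]decan-4β-yl 4-(tert-butyldimethylsilyloxy)benzoate
Product: 26 6α-(tert-butyldiphenylsilyloxy)-4α-isopropyl-1β-methyl-9-oxo-5αH-bicyclo[5.3.0]dec-7-en-4β-yl 4-(tert-butyldimethylsilyloxy)benzoate
Conditions: IBX (2-iodoxybenzoic acid), DMSO–fluorobenzene, 70 °C
Reagents that add atoms: none
Why: IBX dehydrogenation of a ketone through its enol: C10 is flanked by quaternary C1 and offers no β-hydrogen, so desaturation can only occur between C8 and C7.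

**Step 18**
Reactants: 26 6α-(tert-butyldiphenylsilyloxy)-4α-isopropyl-1β-methyl-9-oxo-5αH-bicyclo[5.3.0]dec-7-en-4β-yl 4-(tert-butyldimethylsilyloxy)benzoate
Product: 27 6α-(tert-butyldiphenylsilyloxy)-8-iodo-4α-isopropyl-1β-methyl-9-oxo-5αH-bicyclo[5.3.0]dec-7-en-4β-yl 4-(tert-butyldimethylsilyloxy)benzoate
Conditions: I2, pyridine–CH2Cl2 1:1, 0 °C to rt
Reagents that add atoms: iodine, II
Why: α-Iodination of an enone by a Baylis–Hillman-type addition–elimination sequence: pyridine adds reversibly to C7, the resulting enolate is iodinated at C8 and pyridine is expelled.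

**Step 19**
Reactants: 27 6α-(tert-butyldiphenylsilyloxy)-8-iodo-4α-isopropyl-1β-methyl-9-oxo-5αH-bicyclo[5.3.0]dec-7-en-4β-yl 4-(tert-butyldimethylsilyloxy)benzoate
Product: 28 6α-(tert-butyldiphenylsilyloxy)-4α-isopropyl-1β,8-dimethyl-9-oxo-5αH-bicyclo[5.3.0]dec-7-en-4β-yl 4-(tert-butyldimethylsilyloxy)benzoate
Conditions: Me4Sn, Pd2(dba)3 (5 mol %), AsPh3, CuI (cat.), N-methylpyrrolidone, 60 °C
Reagents that add atoms: tetramethylstannane, C[Sn](C)(C)C
Why: Stille coupling under neutral conditions, accelerated by AsPh3 and CuI, transfers one methyl group to the alkenyl iodide and touches neither the ester nor the silyl ethers.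

**Step 20**
Reactants: 28 6α-(tert-butyldiphenylsilyloxy)-4α-isopropyl-1β,8-dimethyl-9-oxo-5αH-bicyclo[5.3.0]dec-7-en-4β-yl 4-(tert-butyldimethylsilyloxy)benzoate
Product: 29 (3R,3aS,4S,8aR)-4-hydroxy-6,8a-dimethyl-7-oxo-3-(propan-2-yl)-1,2,3,3a,4,7,8,8a-octahydroazulen-3-yl 4-hydroxybenzoate (CNP0153637.1)
Conditions: n-Bu4NF–AcOH 1:1, THF, 0 °C to rt
Reagents that add atoms: none
Why: Fluoride-mediated global desilylation; acetic acid buffering keeps the liberated C6 hydroxyl and the phenol protonated, so neither acyl migration from O4 to O6 nor ester cleavage should take place.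

**Compound list**
1 | 3-methylcyclopent-2-en-1-one | CC1=CC(=O)CC1 | starting material
2 | 2,3-dibromo-3-methylcyclopentan-1-one (not isolated) | CC1(Br)CCC(=O)C1Br | intermediate
3 | 2-bromo-3-methylcyclopent-2-en-1-one | CC1=C(Br)C(=O)CC1 | intermediate
4 | (S)-2-bromo-3-methylcyclopent-2-en-1-ol | BrC1=C(C)CC[C@@H]1O | intermediate
5 | (S)-[(2-bromo-3-methylcyclopent-2-en-1-yl)oxy](tert-butyl)dimethylsilane | BrC1=C(C)CC[C@@H]1O[Si](C)(C)C(C)(C)C | intermediate
6 | potassium vinyltrifluoroborate | C=C[B-](F)(F)F.[K+] | starting material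
7 | (S)-tert-butyldimethyl[(3-methyl-2-vinylcyclopent-2-en-1-yl)oxy]silane | C=CC1=C(C)CC[C@@H]1O[Si](C)(C)C(C)(C)C | intermediate
8 | 2-methoxypropene | COC(C)=C | starting material
9 | 2-methoxyallyl bromide | COC(=C)CBr | intermediate
10 | 2-methoxyallyl cation, trifluoroacetate ion pair (not isolated) | COC(=C)[CH2+].[O-]C(=O)C(F)(F)F | intermediate
11 | (1R,4S)-4-(TBS-oxy)-9-methoxy-1-methylbicyclo[5.3.0]deca-5,8-diene (not isolated) | COC1=CCC=C2[C@@H](O[Si](C)(C)C(C)(C)C)CC[C@]2(C)C1 | intermediate
12 | (1R,4S)-4-(TBS-oxy)-1-methylbicyclo[5.3.0]dec-5-en-9-one (1β-methyl, 4β-OTBS) | O=C1CCC=C2[C@@H](O[Si](C)(C)C(C)(C)C)CC[C@]2(C)C1 | intermediate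
13 | C9 ethylene ketal of 12 | C1CC=C2[C@@H](O[Si](C)(C)C(C)(C)C)CC[C@]2(C)CC13OCCO3 | intermediate
14 | 6α-boryl-5αH adduct of 13 (not isolated) | C1C[C@H]([BH2])[C@@H]2[C@](C)(CC[C@@H]2O[Si](C)(C)C(C)(C)C)CC13OCCO3 | intermediate
15 | 4β-(TBS-oxy)-9,9-(ethylenedioxy)-1β-methyl-5αH-bicyclo[5.3.0]decan-6α-ol | C1C[C@H](O)[C@@H]2[C@](C)(CC[C@@H]2O[Si](C)(C)C(C)(C)C)CC13OCCO3 | intermediate
16 | 4β-(TBS-oxy)-6α-(TBDPS-oxy)-9,9-(ethylenedioxy)-1β-methyl-5αH-bicyclo[5.3.0]decane | C1C[C@H](O[Si](c3ccccc3)(c4ccccc4)C(C)(C)C)[C@@H]2[C@](C)(CC[C@@H]2O[Si](C)(C)C(C)(C)C)CC15OCCO5 | intermediate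
17 | 6α-(TBDPS-oxy)-9,9-(ethylenedioxy)-1β-methyl-5αH-bicyclo[5.3.0]decan-4β-ol | C1C[C@H](O[Si](c3ccccc3)(c4ccccc4)C(C)(C)C)[C@@H]2[C@](C)(CC[C@@H]2O)CC15OCCO5 | intermediate
18 | 6α-(TBDPS-oxy)-9,9-(ethylenedioxy)-1β-methyl-5αH-bicyclo[5.3.0]decan-4-one | C1C[C@H](O[Si](c3ccccc3)(c4ccccc4)C(C)(C)C)[C@@H]2[C@](C)(CCC2=O)CC15OCCO5 | intermediate
19 | 6α-(TBDPS-oxy)-9,9-(ethylenedioxy)-4α-isopropyl-1β-methyl-5αH-bicyclo[5.3.0]decan-4β-ol | C1C[C@H](O[Si](c3ccccc3)(c4ccccc4)C(C)(C)C)[C@@H]2[C@](C)(CC[C@@]2(O)C(C)C)CC15OCCO5 | intermediate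
20 | 4-hydroxybenzoic acid | OC(=O)c1ccc(O)cc1 | starting material
21 | tert-butyldimethylsilyl 4-(TBS-oxy)benzoate | CC(C)(C)[Si](C)(C)OC(=O)c1ccc(O[Si](C)(C)C(C)(C)C)cc1 | intermediate
22 | 4-(TBS-oxy)benzoyl chloride | ClC(=O)c1ccc(O[Si](C)(C)C(C)(C)C)cc1 | intermediate
23 | lithium 4β-alkoxide of 19 (not isolated) | C1C[C@H](O[Si](c3ccccc3)(c4ccccc4)C(C)(C)C)[C@@H]2[C@](C)(CC[C@@]2([O-])C(C)C)CC15OCCO5.[Li+] | intermediate
24 | 4β-[4-(TBS-oxy)benzoate] of 19 | C1C[C@H](O[Si](c3ccccc3)(c4ccccc4)C(C)(C)C)[C@@H]2[C@](C)(CC[C@@]2(OC(=O)c3ccc(O[Si](C)(C)C(C)(C)C)cc3)C(C)C)CC15OCCO5 | intermediate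
25 | C9 ketone from 24 | C1C[C@H](O[Si](c3ccccc3)(c4ccccc4)C(C)(C)C)[C@@H]2[C@](C)(CC[C@@]2(OC(=O)c3ccc(O[Si](C)(C)C(C)(C)C)cc3)C(C)C)CC1=O | intermediate
26 | C7=C8 enone from 25 | C1=C[C@H](O[Si](c3ccccc3)(c4ccccc4)C(C)(C)C)[C@@H]2[C@](C)(CC[C@@]2(OC(=O)c3ccc(O[Si](C)(C)C(C)(C)C)cc3)C(C)C)CC1=O | intermediate
27 | 8-iodo enone | IC1=C[C@H](O[Si](c3ccccc3)(c4ccccc4)C(C)(C)C)[C@@H]2[C@](C)(CC[C@@]2(OC(=O)c3ccc(O[Si](C)(C)C(C)(C)C)cc3)C(C)C)CC1=O | intermediate
28 | 8-methyl enone, bis-silyl ether of the target | CC1=C[C@H](O[Si](c3ccccc3)(c4ccccc4)C(C)(C)C)[C@@H]2[C@](C)(CC[C@@]2(OC(=O)c3ccc(O[Si](C)(C)C(C)(C)C)cc3)C(C)C)CC1=O | intermediate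
29 | (3R,3aS,4S,8aR)-4-hydroxy-6,8a-dimethyl-7-oxo-3-(propan-2-yl)-1,2,3,3a,4,7,8,8a-octahydroazulen-3-yl 4-hydroxybenzoate | CC1=C[C@H](O)[C@@H]2[C@](C)(CC[C@@]2(OC(=O)c2ccc(O)cc2)C(C)C)CC1=O | target

**Step count**
Total step count: 20.
Longest linear sequence: 17 steps (1–4, 6–12, 15–20) from 3-methylcyclopent-2-en-1-one.

**Steps most likely to fail**

Step 6.
- What may go wrong: the cation may be consumed by the transoid rotamer of the diene. The intermediate allyl cation may collapse at C6 to a five-membered ring or lose a proton before the C1–C10 bond closes. The facial bias exerted by the C4 group may also prove too small.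
- Fallback: the same two ring bonds are made by a rhodium-carbenoid route of known type, setting out from diene 7.
- Commercial ethyl 2-diazo-3-oxobutanoate is O-silylated (t-BuMe2SiOTf, Et3N, CH2Cl2, 0 °C) to ethyl 3-(tert-butyldimethylsilyloxy)-2-diazobut-3-enoate F1.
- F1 is added slowly to 7 and dirhodium tetrakis[(S)-(1-adamantyl)(phthalimido)acetate], Rh2(S-PTAD)4, in hexane. The enantiomeric catalyst is used instead if it proves matched to the C4 centre.
- A tandem cyclopropanation/Cope rearrangement starts at the unhindered C6=C7 vinyl group. It should give ethyl (1R,4S)-4,9-bis(TBS-oxy)-1-methylbicyclo[5.3.0]deca-5,8-diene-8-carboxylate F2, in which C7–C8 and C1–C10 are both in place.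
- Et3N·3HF (1 equiv, THF, 0 °C) cleaves only the silyl enol ether and gives the β-keto ester F3.
- Krapcho dealkoxycarbonylation (LiCl, wet DMSO, 140 °C) brings the sequence back to the route at ketone 12.

Step 15.
- What may go wrong: attack of the very hindered pseudoaxial alkoxide on the aroyl chloride may be too slow. Silyl transfer from O6 or loss of the aryl silyl ether could then take over.
- Fallback: the C–O bond is made first with a small, doubly activated carbonyl donor, and the arene is brought in afterwards as a carbon nucleophile, setting out from alcohol 19.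
- KN(SiMe3)2 followed by 1,1'-carbonyldiimidazole (THF, 0 °C to rt) gives the 4β-yl imidazole-1-carboxylate F4.
- [4-(tert-Butyldimethylsilyloxy)phenyl]magnesium bromide F5 is made from commercial (4-bromophenoxy)(tert-butyl)dimethylsilane and Mg in THF.
- F5 displaces the imidazolide at 0 °C in the known ester synthesis from Grignard reagents and alkyl imidazolecarboxylates. The C9 ketal keeps the only other carbonyl masked. The route is rejoined at ester 24.

Step 12.
- What may go wrong: β-hydride transfer from the isopropyl reagent (reduction) may compete. Enolisation may cause loss of the C6 silyloxy group or epimerisation at C5. Facial selectivity may be insufficient for so bulky a nucleophile.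
- Fallback: the group is introduced as a flatter sp2 nucleophile without a transferable β-hydride and saturated afterwards, setting out from ketone 18.
- Isopropenylmagnesium bromide/CeCl3 (THF, −78 °C) gives the 4α-isopropenyl-4β-ol F6.
- Hydrogenation (H2, PtO2, EtOAc, rt) of its only alkene returns to the route at alcohol 19.

**Further compounds**
F1 | step 6 | ethyl 3-(tert-butyldimethylsilyloxy)-2-diazobut-3-enoate | C=C(O[Si](C)(C)C(C)(C)C)C(=[N+]=[N-])C(=O)OCC
F2 | step 6 | ethyl (1R,4S)-4,9-bis(TBS-oxy)-1-methylbicyclo[5.3.0]deca-5,8-diene-8-carboxylate | CC(C)(C)[Si](C)(C)OC1=C(C(=O)OCC)CC=C2[C@@H](O[Si](C)(C)C(C)(C)C)CC[C@]2(C)C1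
F3 | step 6 | ethyl (1R,4S)-4-(TBS-oxy)-1-methyl-9-oxobicyclo[5.3.0]dec-5-ene-8-carboxylate (C8 epimers/enol) | CCOC(=O)C1CC=C2[C@@H](O[Si](C)(C)C(C)(C)C)CC[C@]2(C)CC1=O
F4 | step 15 | 6α-(TBDPS-oxy)-9,9-(ethylenedioxy)-4α-isopropyl-1β-methyl-5αH-bicyclo[5.3.0]decan-4β-yl imidazole-1-carboxylate | C1C[C@H](O[Si](c3ccccc3)(c4ccccc4)C(C)(C)C)[C@@H]2[C@](C)(CC[C@@]2(OC(=O)n3ccnc3)C(C)C)CC15OCCO5
F5 | step 15 | [4-(tert-butyldimethylsilyloxy)phenyl]magnesium bromide | CC(C)(C)[Si](C)(C)Oc1ccc([Mg]Br)cc1
F6 | step 12 | 6α-(TBDPS-oxy)-9,9-(ethylenedioxy)-4α-isopropenyl-1β-methyl-5αH-bicyclo[5.3.0]decan-4β-ol | C1C[C@H](O[Si](c3ccccc3)(c4ccccc4)C(C)(C)C)[C@@H]2[C@](C)(CC[C@@]2(O)C(C)=C)CC15OCCO5
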